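6 questions stand here, and I answer them with one count.

| setting | Wednesday's | Saturday's | Tuesday's | Thursday's | Monday's |
|---|---|---|---|---|---|
| substrate | 0.24 M | 0.24 M (fed, over 1.0 min) | 0.24 M (fed, over 6.0 s) | 0.24 M (fed, over 1.0 min) | 0.24 M |
| partner | 0.228 M (fed, over 1.0 min) | 0.228 M | 0.228 M | 0.228 M | 0.228 M |
| temperature | 110 °C |  | 110 °C | 110 °C |  |
| time | 2.5 min | 2.5 min | 2.5 min | 2.5 min | 2.5 min |
| remark | all else is in the flask from the start; the feed brings no volume worth counting | the addition at 70 °C, then warmed to 110 °C; the feed brings no volume worth counting | all else is in the flask from the start; the feed brings no volume worth counting | all else is in the flask from the start; the feed brings no volume worth counting | everything together at the start at 70 °C, warmed to 110 °C at 1.0 min |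

1. the flask that comes out highest in amount of target, in percent of the substrate charged, or "all alike" when all lie within 1.5 percentage points (Wednesday's / Saturday's / Tuesday's / Thursday's / Monday's / all alike)
2. target at the end, in percent of the substrate charged, Wednesday's
3. target at the end, in percent of the substrate charged, Saturday's
4. target at the end, in percent of the substrate charged, Tuesday's
5. target at the end, in percent of the substrate charged, Thursday's
6. target at the end, in percent of the substrate charged, Monday's

- in percentages every species weighs as the substrate in it: one side product counts as two
- constants are those at 110 °C; use the activation energies for any other temperature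

    substrate → open intermediate (k1 = 0.0334 s⁻¹, Ea1 = 104 kJ mol⁻¹)
    partner → second intermediate (k2 = 0.0281 s⁻¹, Ea2 = 100 kJ mol⁻¹)
    open intermediate + second intermediate → target (k3 = 0.126 M⁻¹ s⁻¹, Ea3 = 79.0 kJ mol⁻¹)
    substrate + open intermediate → side product (k4 = 0.0290 M⁻¹ s⁻¹, Ea4 = 75.0 kJ mol⁻¹)
    (constants at 110 °C)

I turn the first question round: what must be true for a slow feed to beat Tuesday's quick one? A slow feed of substrate should save side product and costs time, so I price the time. My measure is the coupling count: the coupling constant times the partner's charge times the time for which both intermediates stand. Coupling constant and partner's charge together give a rate of 1.72 min⁻¹. I take the coupled share of the open intermediate, as in a second-order reaction between like amounts, as the count divided by one plus the count.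

I let a species wait one lifetime to react, 29.9 s for substrate and 35.6 s for partner, and a fed species wait half the feed time besides. In Tuesday's the partner waits longer, so the coupling count is 3.29. In Thursday's the substrate waits longer, which gives 2.59. Wednesday's feeds the partner, so both waits fall on the partner and the count is 2.43. In the minute at 70 °C, substrate makes 0.0446 turnovers, so I start Saturday's and Monday's at 1.0 min, with 1.56.

The side step against the opening step gives a kept fraction of 0.828, which I hold for every flask, crudely. Mine are then 58.6%, 50.5%, 63.5%, 59.7% and 50.5%, and the highest is Tuesday's.

The coupled shares are 0.767 for Tuesday's and 0.721 for Thursday's. To overtake Tuesday's on this reckoning, Thursday's feed must save 5.22% of the charge over Tuesday's, about a third of the reckoned side loss.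

The forecast names Tuesday's, with 55.5%, 43.5%, 62%, 58% and 44.5% in the order asked, holding that “the small side-product saving from slow substrate feed does not repay the lost time”. We pick the same flask, but my Saturday's figure stands above its own.

Tuesday's gives 64.7%, the highest, with 21.9% of the charge still open intermediate at 2.50 min; Wednesday's gives 58.7%, Saturday's 47.7%, Thursday's 61.5% and Monday's 47.8%. The neighbour of Tuesday's charged with 0.14 M of partner makes the partner the limiting reagent, so I count on the kept open intermediate. Its count is 2.86, and the coupled share of its partner comes to 43.2% of the substrate charged. That neighbour gives 45.5%.

(The numbers of this flask were set for the occasion; the run is a simulation.)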